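**Retrosynthetic overview**
1. The aldehyde is removed last: formylation at the only free arene position of the 6'-isovaleryl-5',7'-dihydroxy spirochromane.
2. The benzene ring is opened by a retro-Claisen to a fused 2-pyranone (enol lactone as acyl donor, side-chain diketone carbon as nucleophile); this locks the ring oxygen para to the acyl group.
3. The dihydropyran ring is opened by a retro hetero-Diels–Alder to a 3-methylidene-pyran-2,4-dione (pyranone + formaldehyde) and (−)-β-pinene; the spiro centre comes from addition anti to the gem-dimethyl bridge.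
4. The keto-pyranone comes from triacetic acid lactone and methyl isovalerate by dianion acylation.
5. Ring order: pyranone template and pinane bicycle are bought; the dihydropyran and benzene rings are then made together in one flask (the template ring is consumed); formylation ends the route.

Assumption: the target is read as the adduct of (1S,5S)-(−)-β-pinene with the chromane oxygen on the face of the spiro carbon anti to the gem-dimethyl bridge, i.e. (1R,2R,5S) in spiro[bicyclo[3.1.1]heptane-2,2'-chromane] numbering; commercial (−)-β-pinene of high enantiomeric purity is used.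

**Step 1**
Reactants: 1 4-hydroxy-6-methyl-2H-pyran-2-one (triacetic acid lactone); 2 methyl 3-methylbutanoate (methyl isovalerate)
Product: 4 4-hydroxy-6-(4-methyl-2-oxopentyl)-2H-pyran-2-one, via dilithio dianion 3 (not isolated)
Conditions: 1 (2.2 equiv), LiN(iPr)2 (4.5 equiv), THF/DMPU, −78 °C; then 2 (1.0 equiv), −78 → 0 °C; aq. HCl
Reagents that add atoms: none
Why: Claisen-type acylation of a dianion, in which deprotonation of the 4-OH and then of the vinylogous 6-methyl group gives dianion 3, which attacks the ester only through its far more nucleophilic CH2 terminus while the excess dianion stores the more acidic product as its enolate; no stereocentre is formed.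

**Step 2**
Reactants: 4 4-hydroxy-6-(4-methyl-2-oxopentyl)-2H-pyran-2-one; 5 formaldehyde (charged as paraformaldehyde); 6 (1S,5S)-(−)-β-pinene
Product: 10 1-[(1R,2R,5S)-5',7'-dihydroxy-6,6-dimethylspiro[bicyclo[3.1.1]heptane-2,2'-chromane]-6'-yl]-3-methylbutan-1-one, via methylidene pyrandione 7 (not isolated), via spiro pyranopyranone 8 (not isolated), via ring-opened methyl ester 9 (not isolated)
Conditions: 5 (1.2 equiv), 6 (8 equiv), ethylenediammonium diacetate (10 mol %), 1,4-dioxane, 100 °C, sealed tube; evaporate; then Mg(OMe)2 (5 equiv), MeOH, 65 °C; cold 1 N HCl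
Reagents that add atoms: none
Why: Proposed new method: a domino Knoevenagel condensation/inverse-electron-demand hetero-Diels–Alder reaction followed in the same flask by base-triggered lactone opening and Claisen (Dieckmann-type) aromatisation, in which the acidic pyranone condenses with formaldehyde at C3 to the 1-oxadiene 7, its CH2 terminus bonds to the =CH2 carbon of 6 while the ketone oxygen bonds to the tertiary alkene carbon from the face anti to the gem-dimethyl bridge (this sets the spiro centre as 2R, the two bridgeheads of 6 are untouched), and methoxide then opens the enol lactone of 8 to the magnesium-chelated diketo ester 9, whose central diketone carbon can only close a six-membered ring onto the ester and so gives the phloroglucinol with the ring oxygen fixed para to the acyl group; the closest known reaction types are the three-component formaldehyde/alkene trapping of 4-hydroxycoumarin-type enols and the Mg(OMe)2 conversion of 4-hydroxy-6-(2-oxoalkyl)-2-pyranones into acylphloroglucinols.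

**Step 3**
Reactants: 10 1-[(1R,2R,5S)-5',7'-dihydroxy-6,6-dimethylspiro[bicyclo[3.1.1]heptane-2,2'-chromane]-6'-yl]-3-methylbutan-1-one
Product: 12 euglobal G3, (1R,2R,5S)-5',7'-dihydroxy-6,6-dimethyl-6'-(3-methylbutanoyl)spiro[bicyclo[3.1.1]heptane-2,2'-chromane]-8'-carbaldehyde, via aryl iminium chloride 11 (not isolated)
Conditions: POCl3 (1.3 equiv), DMF (3 equiv), MeCN, 0 °C → rt; then H2O, rt
Reagents that add atoms: N,N-dimethylformamide, CN(C)C=O (formyl carbon); water, O (formyl oxygen)
Why: Vilsmeier–Haack formylation (electrophilic aromatic substitution), in which the chloroiminium ion from DMF and POCl3 attacks C8', the only free ring position and one activated by three oxygen donors, and water hydrolyses iminium salt 11 to the aldehyde under conditions free of strong Lewis acid, so the tertiary aryl ether and the three stereocentres stay intact.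

**Compound list**
1 | 4-hydroxy-6-methyl-2H-pyran-2-one (triacetic acid lactone) | CC1=CC(O)=CC(=O)O1 | starting material
2 | methyl 3-methylbutanoate (methyl isovalerate) | COC(=O)CC(C)C | starting material
3 | dilithium salt of the dianion of 1 (4-oxido, 6-CH2 carbanion) | [Li+].[Li+].[CH2-]C1=CC([O-])=CC(=O)O1 | intermediate
4 | 4-hydroxy-6-(4-methyl-2-oxopentyl)-2H-pyran-2-one | CC(C)CC(=O)CC1=CC(O)=CC(=O)O1 | intermediate
5 | formaldehyde (charged as paraformaldehyde) | C=O | starting material
6 | (1S,5S)-6,6-dimethyl-2-methylidenebicyclo[3.1.1]heptane, (−)-β-pinene | C=C1CC[C@H]2C[C@@H]1C2(C)C | starting material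
7 | 3-methylidene-6-(4-methyl-2-oxopentyl)-2H-pyran-2,4(3H)-dione | C=C1C(=O)C=C(CC(=O)CC(C)C)OC1=O | intermediate
8 | (1R,2R,5S)-6,6-dimethyl-7'-(4-methyl-2-oxopentyl)-3',4'-dihydro-5'H-spiro[bicyclo[3.1.1]heptane-2,2'-pyrano[4,3-b]pyran]-5'-one (ether oxygen anti to the gem-dimethyl bridge) | CC(C)CC(=O)CC1=CC2=C(CC[C@@]3(CC[C@H]4C[C@@H]3C4(C)C)O2)C(=O)O1 | intermediate
9 | methyl (1R,2R,5S)-6,6-dimethyl-6'-(6-methyl-2,4-dioxoheptyl)-3',4'-dihydrospiro[bicyclo[3.1.1]heptane-2,2'-pyran]-5'-carboxylate | CC(C)CC(=O)CC(=O)CC1=C(CC[C@@]2(CC[C@H]3C[C@@H]2C3(C)C)O1)C(=O)OC | intermediate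
10 | 1-[(1R,2R,5S)-5',7'-dihydroxy-6,6-dimethylspiro[bicyclo[3.1.1]heptane-2,2'-chromane]-6'-yl]-3-methylbutan-1-one | CC(C)CC(=O)c1c(O)cc2c(c1O)CC[C@@]1(CC[C@H]3C[C@@H]1C3(C)C)O2 | intermediate
11 | N-{[(1R,2R,5S)-5',7'-dihydroxy-6,6-dimethyl-6'-(3-methylbutanoyl)spiro[bicyclo[3.1.1]heptane-2,2'-chromane]-8'-yl]methylidene}-N-methylmethanaminium chloride | CC(C)CC(=O)c1c(O)c(C=[N+](C)C)c2c(c1O)CC[C@@]1(CC[C@H]3C[C@@H]1C3(C)C)O2.[Cl-] | intermediate
12 | euglobal G3, (1R,2R,5S)-5',7'-dihydroxy-6,6-dimethyl-6'-(3-methylbutanoyl)spiro[bicyclo[3.1.1]heptane-2,2'-chromane]-8'-carbaldehyde | CC(C)CC(=O)c1c(O)c(C=O)c2c(c1O)CC[C@@]1(CC[C@H]3C[C@@H]1C3(C)C)O2 | target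

**Totals**
Total step count: 3. Longest linear sequence: 3 steps (1 → 4 → 10 → 12).

**Steps most likely to fail, with fallbacks**

Step 2 is the most exposed. The heterodiene 7 may be captured by a second pyranone or by the enol of the side-chain ketone before β-pinene adds. The lactone carbonyl may close the cycloaddition instead of the ketone carbonyl, giving a 4-pyranone isomer that would end as the regioisomeric chromane with the ring oxygen ortho to the acyl group. β-Pinene may also react as an ene donor, or its skeleton may open if the cycloaddition becomes too cationic. Fallback: set out from 1 and form the two rings in two separate operations, adding the side chain in between. Lactone 1, 5 and 6 under the conditions of the first half of step 2 give (1R,2R,5S)-6,6,7'-trimethyl-3',4'-dihydro-5'H-spiro[bicyclo[3.1.1]heptane-2,2'-pyrano[4,3-b]pyran]-5'-one F2. It carries no enolisable ketone and is freed from the 4-pyranone isomer by chromatography. LiN(iPr)2 (1.1 equiv, THF, −78 °C) then removes a proton from the 7'-methyl group, the ring position next to the lactone carbonyl being blocked. N-methoxy-N,3-dimethylbutanamide (CC(C)CC(=O)N(C)OC) acylates the anion. This comes back to the route at 8, now isolated and regio-pure, which Mg(OMe)2 in MeOH converts into 10 as in the second half of step 2.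

Step 1 can stall because the dianion may take a proton from the enolisable ester instead of attacking it. Fallback: set out from 1 and build the ketone by aldol addition and oxidation. Dianion 3 adds to 3-methylbutanal (CC(C)CC=O) at −78 °C to give 4-hydroxy-6-(2-hydroxy-4-methylpentyl)-2H-pyran-2-one F1. Dess–Martin periodinane (CH2Cl2, rt) oxidises its secondary alcohol, and the sequence comes back to the route at 4.

Step 3 can go astray if the chloroiminium ion attacks the enolisable CH2 beside the aryl ketone (chromone formation with an ortho hydroxyl), or if the acid released on hydrolysis ionises the tertiary aryl ether. Fallback: set out from 10 and use a magnesium-templated hydroxymethylation with internal redox instead of an iminium electrophile (MgCl2, Et3N, excess 5, MeCN, reflux). The magnesium phenoxide delivers formaldehyde to C8' and gives 1-[(1R,2R,5S)-5',7'-dihydroxy-8'-(hydroxymethyl)-6,6-dimethylspiro[bicyclo[3.1.1]heptane-2,2'-chromane]-6'-yl]-3-methylbutan-1-one F3. Its magnesium alkoxide passes a hydride to a second formaldehyde in the same flask, and the sequence comes back to the route at 12.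

**Further compounds**
F1 | step 1 | 4-hydroxy-6-(2-hydroxy-4-methylpentyl)-2H-pyran-2-one (racemic carbinol) | CC(C)CC(O)CC1=CC(O)=CC(=O)O1
F2 | step 2 | (1R,2R,5S)-6,6,7'-trimethyl-3',4'-dihydro-5'H-spiro[bicyclo[3.1.1]heptane-2,2'-pyrano[4,3-b]pyran]-5'-one | CC1=CC2=C(CC[C@@]3(CC[C@H]4C[C@@H]3C4(C)C)O2)C(=O)O1
F3 | step 3 | 1-[(1R,2R,5S)-5',7'-dihydroxy-8'-(hydroxymethyl)-6,6-dimethylspiro[bicyclo[3.1.1]heptane-2,2'-chromane]-6'-yl]-3-methylbutan-1-one | CC(C)CC(=O)c1c(O)c(CO)c2c(c1O)CC[C@@]1(CC[C@H]3C[C@@H]1C3(C)C)O2
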